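**Plan**

1. Numbering used in the discussion only: six-membered ring C1(=CH2)–C2–C6–C7–C8–C9; five-membered ring C2–C3–C4(=O)–C5–C6; C10 is the CH(OAc) carbon on C5; C11/C12 are the oxirane carbons on C7.
2. Retrosynthesis: cut the three ester C–O bonds and the oxirane C12–O bond (from a 1,2-diol), return C1=CH2 to C1=O, then cut C2–C3, then C5–C6, and finally open the six-membered ring at C8=C9 and C6–C7 (aldol/Michael).
3. Feature used: with C1 as a ketone (the exocyclic methylene is a masked carbonyl), C2 and C3 are the α-carbons of the C1 and C4 carbonyls. C2–C3 is therefore the central bond of a 1,4-diketone and can be made by oxidative coupling of two enolates; C2 then lies next to C1=O and equilibrates to the trans ring fusion.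
4. Forward: six-membered ring first (organocatalytic Michael/aldol, dihydroxylation, dehydrogenation), then C5–C6 by vinylogous Mukaiyama–Michael addition of a β-keto ester unit carrying C3–C5 and C10, then the five-membered ring at C2–C3, methylenation, decarboxylation, oxirane, three acylations.
5. Stereochemistry: C11 from (S)-citramalic acid; C7 from the (S)-prolinol catalyst; C8/C9 by OsO4 anti to C7; C6 by trans addition; C2 and C5 by equilibration; C10 from ethyl (S)-3-hydroxybutanoate; the acyl stereocentre from (R)-2-methylbutanoic acid; the Z-alkene from syn-carbocupration.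

Key step: step 12

Remark: the natural configuration at C5 (side chain trans to C7 on the cyclopentanone) is assumed to be the thermodynamically preferred one; the route sets it by base equilibration.

**Route**

Step 1
Reactants: 1 (S)-citramalic acid
Product: 2 (2S)-2-methylbutane-1,2,4-triol
Conditions: BH3·SMe2, THF, 0 → 65 °C; MeOH quench
Reagents that add atoms: none
Why: Borane reduces both carboxyl groups to primary alcohols without touching the tertiary carbinol (carboxylic acid reduction), so C11 comes unchanged from the chiral pool.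

Step 2
Reactants: 2 (2S)-2-methylbutane-1,2,4-triol
Product: 3 2-[(4S)-2,2,4-trimethyl-1,3-dioxolan-4-yl]ethan-1-ol
Conditions: 2,2-dimethoxypropane, TsOH (cat.), acetone, 23 °C
Reagents that add atoms: 2,2-dimethoxypropane COC(C)(C)OC
Why: Acid-catalysed ketalisation under thermodynamic control should give the five-membered dioxolane of the tertiary/primary 1,2-diol and leave the remote primary alcohol free (acetonide formation).

Step 3
Reactants: 3 2-[(4S)-2,2,4-trimethyl-1,3-dioxolan-4-yl]ethan-1-ol
Product: 4 2-[(4S)-2,2,4-trimethyl-1,3-dioxolan-4-yl]acetaldehyde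
Conditions: TEMPO (cat.), PhI(OAc)2, CH2Cl2, 23 °C
Reagents that add atoms: none
Why: Nitroxyl-catalysed oxidation of the primary alcohol stops at the aldehyde in anhydrous medium, and the quaternary C11 cannot epimerise (TEMPO oxidation).

Step 4
Reactants: 4 2-[(4S)-2,2,4-trimethyl-1,3-dioxolan-4-yl]acetaldehyde; 5 but-3-en-2-one
Product: 7 (4R)-4-[(4S)-2,2,4-trimethyl-1,3-dioxolan-4-yl]cyclohex-2-en-1-one, via keto aldehyde 6 (not isolated)
Conditions: (S)-α,α-diphenylprolinol trimethylsilyl ether (10 mol %), ethyl 3,4-dihydroxybenzoate (20 mol %), neat, 4 °C; then LiOH, i-PrOH, 23 °C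
Reagents that add atoms: none
Why: Enamine-catalysed Michael addition to the enone followed by intramolecular aldol condensation (Robinson-type annulation) builds the six-membered ring; the CPh2(OSiMe3) group of the (S)-catalyst blocks one face of the (E)-enamine, so C7 should form R as drawn.

Step 5
Reactants: 7 (4R)-4-[(4S)-2,2,4-trimethyl-1,3-dioxolan-4-yl]cyclohex-2-en-1-one
Product: 8 (2S,3S,4R)-2,3-dihydroxy-4-[(4S)-2,2,4-trimethyl-1,3-dioxolan-4-yl]cyclohexan-1-one
Conditions: OsO4 (2 mol %), N-methylmorpholine N-oxide, acetone/H2O, 23 °C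
Reagents that add atoms: osmium tetroxide O=[Os](=O)(=O)=O (catalytic oxygen carrier); N-methylmorpholine N-oxide C[N+]1([O-])CCOCC1; water O
Why: Catalytic syn-dihydroxylation (Upjohn conditions) of the enone C8=C9 bond should occur on the face opposite the bulky C7 dioxolanyl group, giving the cis-diol with both oxygens trans to C7.

Step 6
Reactants: 8 (2S,3S,4R)-2,3-dihydroxy-4-[(4S)-2,2,4-trimethyl-1,3-dioxolan-4-yl]cyclohexan-1-one
Product: 9 (2S,3S,4R)-2,3-(isopropylidenedioxy)-4-[(4S)-2,2,4-trimethyl-1,3-dioxolan-4-yl]cyclohexan-1-one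
Conditions: 2,2-dimethoxypropane, PPTS (cat.), CH2Cl2, 23 °C
Reagents that add atoms: 2,2-dimethoxypropane COC(C)(C)OC
Why: The cis-1,2-diol is protected as the cis-fused dioxolane, which also locks C9 against epimerisation next to the ketone (acetonide formation).

Step 7
Reactants: 9 (2S,3S,4R)-2,3-(isopropylidenedioxy)-4-[(4S)-2,2,4-trimethyl-1,3-dioxolan-4-yl]cyclohexan-1-one
Product: 11 (4R,5S,6S)-5,6-(isopropylidenedioxy)-4-[(4S)-2,2,4-trimethyl-1,3-dioxolan-4-yl]cyclohex-2-en-1-one, via silyl enol ether 10 (not isolated)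
Conditions: LiN(iPr)2, Me3SiCl, THF, −78 °C; then Pd(OAc)2 (1.05 equiv), MeCN, 23 °C
Reagents that add atoms: none
Why: Kinetic deprotonation should take the C2 methylene rather than the alkoxy-substituted C9 methine, and the regiodefined silyl enol ether is dehydrogenated by divalent palladium to the C2=C6 enone (Saegusa–Ito oxidation).

Step 8
Reactants: 12 ethyl (S)-3-hydroxybutanoate
Product: 13 methyl (5S)-5-hydroxy-3-oxohexanoate
Conditions: LiN(iPr)2, methyl acetate (3.5 equiv of enolate), THF, −78 → −40 °C; aq NH4Cl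
Reagents that add atoms: methyl acetate COC(C)=O
Why: Crossed Claisen condensation of the acetate enolate with the ester, which is shielded from enolisation and β-elimination as its lithium alkoxide, extends the chain to the β-keto ester while C10 stays S.

Step 9
Reactants: 13 methyl (5S)-5-hydroxy-3-oxohexanoate
Product: 14 methyl (5S)-5-[(tert-butyldimethylsilyl)oxy]-3-oxohexanoate
Conditions: t-BuMe2SiCl, imidazole, DMF, 23 °C
Reagents that add atoms: tert-butyldimethylsilyl chloride CC(C)(C)[Si](C)(C)Cl
Why: Silylation of the secondary alcohol (silyl ether protection) blocks the C10 hydroxyl for the enolate chemistry that follows.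

Step 10
Reactants: 14 methyl (5S)-5-[(tert-butyldimethylsilyl)oxy]-3-oxohexanoate
Product: 16 (5S)-5-[(tert-butyldimethylsilyl)oxy]-1-methoxy-1,3-bis[(trimethylsilyl)oxy]hexa-1,3-diene, via mono silyl enol ether 15 (not isolated)
Conditions: Me3SiCl, Et3N, hexane, 23 °C; filter, concentrate; then LiN(iPr)2, Me3SiCl, THF, −78 °C
Reagents that add atoms: chlorotrimethylsilane C[Si](C)(C)Cl
Why: O-Silylation of the β-keto ester and then of its γ-deprotonated dienolate at −78 °C gives the 1,3-bis(silyloxy)diene, a γ-nucleophilic acetoacetate equivalent (silyl dienol ether formation).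

Step 11
Reactants: 11 (4R,5S,6S)-5,6-(isopropylidenedioxy)-4-[(4S)-2,2,4-trimethyl-1,3-dioxolan-4-yl]cyclohex-2-en-1-one; 16 (5S)-5-[(tert-butyldimethylsilyl)oxy]-1-methoxy-1,3-bis[(trimethylsilyl)oxy]hexa-1,3-diene
Product: 18 keto β-keto ester (C5 epimers), via bis-silyl adduct 17 (not isolated)
Conditions: Me3SiOTf (10 mol %), CH2Cl2, −78 °C; then aq citric acid, THF, 0 °C
Reagents that add atoms: none
Why: Vinylogous Mukaiyama–Michael addition should join the diene terminus (C5) to C6 anti to the C7 substituent, setting the trans C6/C7 relation, while C5 forms as an epimer mixture that is equilibrated in step 14; mild acid then hydrolyses both silyl enol ethers.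

Step 12
Reactants: 18 keto β-keto ester (C5 epimers)
Product: 20 trans-fused diketo ester, via C2-epimeric diketo ester 19 (not isolated)
Conditions: LiN(iPr)2 (2.2 equiv), THF, −78 °C; [Fe(DMF)3Cl2][FeCl4] (2.3 equiv), −78 → 0 °C, slow addition at low concentration; aq NH4Cl; then DBU (cat.), CH2Cl2, 23 °C
Reagents that add atoms: none
Why: Two equivalents of amide base give the bis-enolate (C3 of the β-keto ester and C2 of the ring ketone, the C2 methylene being taken in preference to the alkoxy-substituted, equatorial C9–H); one-electron oxidation by the trivalent iron salt produces the doubly stabilised C3 radical, which adds to the C2=C1 enolate, and a second oxidation restores the C1 ketone, so C2–C3 is made as the central bond of a 1,4-diketone. The closest known reaction type is the intramolecular oxidative heterocoupling of a ketone enolate with a malonate or ester enolate mediated by trivalent iron or divalent copper salts. The five-membered ring closes in the 5-exo-trig mode (C3 onto C2 of the enolate double bond, which stays outside the new ring). The new stereocentre C2 lies α to the C1 ketone and is equilibrated by DBU to the trans ring fusion, in which C2–C3 is equatorial, because the cis isomer would set C3 syn-axial to the axial C9–O bond; C3 remains enolisable and is deleted in step 14. The selectivities needed are enolisation at C2 and C3 only and intramolecular hetero-coupling over dimerisation, which the acidity order, the poor orbital alignment of C9–H, the short tether and the low concentration should secure.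

Step 13
Reactants: 20 trans-fused diketo ester
Product: 21 C1-methylene β-keto ester
Conditions: Ph3PCH3Br (4 equiv), KOtBu, THF/toluene, 0 → 70 °C
Reagents that add atoms: methyltriphenylphosphonium bromide C[P+](c1ccccc1)(c1ccccc1)c1ccccc1.[Br-]
Why: The first equivalent of ylide turns the β-keto ester into its enolate, which masks the C4 carbonyl, so Wittig methylenation should take place at the C1 ketone only.

Step 14
Reactants: 21 C1-methylene β-keto ester
Product: 22 C1-methylene ketone (C5 defined)
Conditions: LiCl, H2O, DMSO, 130 °C; then K2CO3 (cat.), MeOH, 23 °C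
Reagents that add atoms: none
Why: Krapcho dealkoxycarbonylation removes the helper ester at C3, and catalytic base then equilibrates C5 through the C4 enolate to the epimer with the side chain trans to C7.

Step 15
Reactants: 22 C1-methylene ketone (C5 defined)
Product: 23 tetraol
Conditions: AcOH/H2O (4:1), 40 °C
Reagents that add atoms: none
Why: Aqueous acid hydrolyses both isopropylidene acetals while the hindered secondary silyl ether should remain (acetal hydrolysis).

Step 16
Reactants: 23 tetraol
Product: 25 epoxy diol, via primary tosylate 24 (not isolated)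
Conditions: TsCl (1.05 equiv), pyridine, 0 °C; then K2CO3, MeOH, 23 °C
Reagents that add atoms: none
Why: Only the primary C12 hydroxyl should be sulfonylated, and the adjacent tertiary alkoxide closes the oxirane by 3-exo-tet displacement (intramolecular Williamson etherification) without touching the C11–O bond, so C11 stays S.

Step 17
Reactants: 26 ethyl pent-2-ynoate
Product: 27 ethyl (Z)-3-methylpent-2-enoate
Conditions: Me2CuLi (from CuI and MeLi), THF, −78 °C; MeOH quench at −78 °C
Reagents that add atoms: lithium dimethylcuprate [Li+].C[Cu-]C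
Why: syn-Carbocupration of the ynoate puts methyl and copper on the same side, and protonation at −78 °C with retention gives the Z-enoate with ethyl cis to the ester.

Step 18
Reactants: 27 ethyl (Z)-3-methylpent-2-enoate
Product: 28 (Z)-3-methylpent-2-enoic acid
Conditions: LiOH, THF/H2O, 23 °C; HCl to pH 2
Reagents that add atoms: lithium hydroxide [Li+].[OH-]
Why: Saponification (ester hydrolysis) frees the acid without changing the alkene geometry.

Step 19
Reactants: 28 (Z)-3-methylpent-2-enoic acid
Product: 29 (Z)-3-methylpent-2-enoyl chloride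
Conditions: (COCl)2, DMF (cat.), CH2Cl2, 0 °C
Reagents that add atoms: oxalyl chloride O=C(Cl)C(Cl)=O
Why: Oxalyl chloride converts the acid to the acid chloride under base-free conditions that leave the Z-alkene in place (acyl chloride formation).

Step 20
Reactants: 25 epoxy diol; 29 (Z)-3-methylpent-2-enoyl chloride
Product: 30 C8 mono-ester
Conditions: Me2SnCl2 (5 mol %), K2CO3, THF, 0 → 23 °C
Reagents that add atoms: none
Why: Tin-mediated monoacylation of the cis-diol through a stannylene intermediate should acylate the equatorial C8 oxygen and leave the axial allylic C9 hydroxyl free (regioselective acylation).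

Step 21
Reactants: 30 C8 mono-ester; 31 (R)-2-methylbutanoic acid
Product: 32 C8,C9 diester silyl ether
Conditions: DCC, DMAP (cat.), CH2Cl2, 0 → 23 °C
Reagents that add atoms: none
Why: Steglich esterification of the remaining axial C9 hydroxyl with the enantiopure acid at low temperature introduces the second ester without epimerising its α-centre.

Step 22
Reactants: 32 C8,C9 diester silyl ether
Product: 34 CNP0262178.2, via C10 alcohol 33 (not isolated)
Conditions: HF·pyridine, pyridine, THF, 0 → 23 °C; aq NaHCO3 work-up; then Ac2O, pyridine, DMAP (cat.), CH2Cl2, 0 °C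
Reagents that add atoms: acetic anhydride CC(=O)OC(C)=O
Why: Fluoride cleaves the silyl ether without opening the oxirane, and the β-hydroxy ketone is acetylated at once under mild conditions that avoid β-elimination (desilylation, then acetylation).

**Compound list**

1 | (S)-citramalic acid, (2S)-2-hydroxy-2-methylbutanedioic acid | OC(=O)C[C@@](O)(C)C(=O)O | starting material
2 | (2S)-2-methylbutane-1,2,4-triol | OCC[C@@](O)(C)CO | intermediate
3 | 2-[(4S)-2,2,4-trimethyl-1,3-dioxolan-4-yl]ethan-1-ol | OCC[C@@]1(C)COC(C)(C)O1 | intermediate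
4 | 2-[(4S)-2,2,4-trimethyl-1,3-dioxolan-4-yl]acetaldehyde | O=CC[C@@]1(C)COC(C)(C)O1 | intermediate
5 | but-3-en-2-one | C=CC(C)=O | starting material
6 | (2S)-5-oxo-2-[(4S)-2,2,4-trimethyl-1,3-dioxolan-4-yl]hexanal (keto aldehyde) | O=C[C@@H](CCC(C)=O)[C@@]1(C)COC(C)(C)O1 | intermediate
7 | (4R)-4-[(4S)-2,2,4-trimethyl-1,3-dioxolan-4-yl]cyclohex-2-en-1-one | O=C1CC[C@@H]([C@@]2(C)COC(C)(C)O2)C=C1 | intermediate
8 | (2S,3S,4R)-2,3-dihydroxy-4-[(4S)-2,2,4-trimethyl-1,3-dioxolan-4-yl]cyclohexan-1-one | O=C1CC[C@@H]([C@@]2(C)COC(C)(C)O2)[C@H](O)[C@@H]1O | intermediate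
9 | (2S,3S,4R)-2,3-(isopropylidenedioxy)-4-[(4S)-2,2,4-trimethyl-1,3-dioxolan-4-yl]cyclohexan-1-one | O=C1CC[C@@H]([C@@]2(C)COC(C)(C)O2)[C@@H]3OC(C)(C)O[C@H]13 | intermediate
10 | trimethylsilyl enol ether of 9 (C1–OSiMe3, C1=C2) | C[Si](C)(C)OC1=CC[C@@H]([C@@]2(C)COC(C)(C)O2)[C@@H]3OC(C)(C)O[C@H]13 | intermediate
11 | (4R,5S,6S)-5,6-(isopropylidenedioxy)-4-[(4S)-2,2,4-trimethyl-1,3-dioxolan-4-yl]cyclohex-2-en-1-one | O=C1C=C[C@@H]([C@@]2(C)COC(C)(C)O2)[C@@H]3OC(C)(C)O[C@H]13 | intermediate
12 | ethyl (S)-3-hydroxybutanoate | CCOC(=O)C[C@H](C)O | starting material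
13 | methyl (5S)-5-hydroxy-3-oxohexanoate | COC(=O)CC(=O)C[C@H](C)O | intermediate
14 | methyl (5S)-5-[(tert-butyldimethylsilyl)oxy]-3-oxohexanoate | COC(=O)CC(=O)C[C@H](C)O[Si](C)(C)C(C)(C)C | intermediate
15 | methyl (5S)-5-[(tert-butyldimethylsilyl)oxy]-3-[(trimethylsilyl)oxy]hex-2-enoate (alkene geometry not defined) | COC(=O)C=C(O[Si](C)(C)C)C[C@H](C)O[Si](C)(C)C(C)(C)C | intermediate
16 | (5S)-5-[(tert-butyldimethylsilyl)oxy]-1-methoxy-1,3-bis[(trimethylsilyl)oxy]hexa-1,3-diene (alkene geometries not defined) | COC(O[Si](C)(C)C)=CC(O[Si](C)(C)C)=C[C@H](C)O[Si](C)(C)C(C)(C)C | intermediate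
17 | bis-silyl Michael adduct: C1=C2 trimethylsilyl enol ether of the ring ketone, C6 side chain as the C4=C3 trimethylsilyl enol ether of the β-keto ester; C5 not defined | C[Si](C)(C)OC1=C[C@H](C(C(O[Si](C)(C)C)=CC(=O)OC)[C@H](C)O[Si](C)(C)C(C)(C)C)[C@@H]([C@@]2(C)COC(C)(C)O2)[C@@H]3OC(C)(C)O[C@H]13 | intermediate
18 | keto β-keto ester: ketone 9 carrying at C6, trans to C7, the chain CH[CH(OSi-t-BuMe2)CH3]–CO–CH2–CO2Me; C5 epimers | O=C1C[C@H](C(C(=O)CC(=O)OC)[C@H](C)O[Si](C)(C)C(C)(C)C)[C@@H]([C@@]2(C)COC(C)(C)O2)[C@@H]3OC(C)(C)O[C@H]13 | intermediate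
19 | bicyclic diketo ester as formed, C2 epimer mixture (C3, C5 not defined) | O=C1C2C(C(=O)OC)C(=O)C([C@H](C)O[Si](C)(C)C(C)(C)C)[C@@H]2[C@@H]([C@@]3(C)COC(C)(C)O3)[C@@H]3OC(C)(C)O[C@H]13 | intermediate
20 | trans-fused bicyclic diketo ester: C1=O, C4=O, CO2Me on C3, C10 silyl ether, both acetonides (C3, C5 not defined) | O=C1[C@H]2C(C(=O)OC)C(=O)C([C@H](C)O[Si](C)(C)C(C)(C)C)[C@@H]2[C@@H]([C@@]3(C)COC(C)(C)O3)[C@@H]3OC(C)(C)O[C@H]13 | intermediate
21 | C1-methylene β-keto ester (C3, C5 not defined) | C=C1[C@H]2C(C(=O)OC)C(=O)C([C@H](C)O[Si](C)(C)C(C)(C)C)[C@@H]2[C@@H]([C@@]3(C)COC(C)(C)O3)[C@@H]3OC(C)(C)O[C@H]13 | intermediate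
22 | C1-methylene trans-hydrindan-4-one with C5 side chain trans to C7, C10 silyl ether, both acetonides | C=C1[C@H]2CC(=O)[C@@H]([C@H](C)O[Si](C)(C)C(C)(C)C)[C@@H]2[C@@H]([C@@]3(C)COC(C)(C)O3)[C@@H]3OC(C)(C)O[C@H]13 | intermediate
23 | tetraol (C8, C9, C11, C12 hydroxyls; C10 silyl ether) | C=C1[C@H]2CC(=O)[C@@H]([C@H](C)O[Si](C)(C)C(C)(C)C)[C@@H]2[C@@H]([C@@](O)(C)CO)[C@H](O)[C@@H]1O | intermediate
24 | C12 4-methylbenzenesulfonate of 23 (primary tosylate) | C=C1[C@H]2CC(=O)[C@@H]([C@H](C)O[Si](C)(C)C(C)(C)C)[C@@H]2[C@@H]([C@@](O)(C)COS(=O)(=O)c2ccc(C)cc2)[C@H](O)[C@@H]1O | intermediate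
25 | epoxy diol: (S)-2-methyloxiran-2-yl on C7, free C8 and C9 hydroxyls, C10 silyl ether | C=C1[C@H]2CC(=O)[C@@H]([C@H](C)O[Si](C)(C)C(C)(C)C)[C@@H]2[C@@H]([C@@]2(C)CO2)[C@H](O)[C@@H]1O | intermediate
26 | ethyl pent-2-ynoate | CCC#CC(=O)OCC | starting material
27 | ethyl (Z)-3-methylpent-2-enoate | CC/C(C)=C\C(=O)OCC | intermediate
28 | (Z)-3-methylpent-2-enoic acid | CC/C(C)=C\C(=O)O | intermediate
29 | (Z)-3-methylpent-2-enoyl chloride | CC/C(C)=C\C(Cl)=O | intermediate
30 | C8 (Z)-3-methylpent-2-enoate of 25, free C9 hydroxyl | C=C1[C@H]2CC(=O)[C@@H]([C@H](C)O[Si](C)(C)C(C)(C)C)[C@@H]2[C@@H]([C@@]2(C)CO2)[C@H](OC(=O)/C=C(/C)CC)[C@@H]1O | intermediate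
31 | (R)-2-methylbutanoic acid | CC[C@@H](C)C(=O)O | starting material
32 | C8 (Z)-3-methylpent-2-enoate, C9 (R)-2-methylbutanoate, C10 silyl ether | C=C1[C@H]2CC(=O)[C@@H]([C@H](C)O[Si](C)(C)C(C)(C)C)[C@@H]2[C@@H]([C@@]2(C)CO2)[C@H](OC(=O)/C=C(/C)CC)[C@@H]1OC(=O)[C@H](C)CC | intermediate
33 | C10 alcohol (desilylated 32) | C=C1[C@H]2CC(=O)[C@@H]([C@H](C)O)[C@@H]2[C@@H]([C@@]2(C)CO2)[C@H](OC(=O)/C=C(/C)CC)[C@@H]1OC(=O)[C@H](C)CC | intermediate
34 | CNP0262178.2 | C=C1[C@H]2CC(=O)[C@@H]([C@H](C)OC(C)=O)[C@@H]2[C@@H]([C@@]2(C)CO2)[C@H](OC(=O)/C=C(/C)CC)[C@@H]1OC(=O)[C@H](C)CC | target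

**Step count and risks**

Total step count: 22. Longest linear sequence: 16 (steps 1–7, 11–16, 20–22).

Steps most likely to fail:

Step 12. The bis-enolate may dimerise or be over-oxidised (α-chlorination, enone formation), or enolisation may stray to C9 and expel the C8 oxygen by β-elimination. The fallback sets out from 18 and returns at 21, replacing enolate oxidation by carbenoid C–H insertion. Wittig methylenation of the C1 ketone of 18 (Ph3PCH3Br, KOtBu, β-keto ester masked as its enolate) would give the methylene keto ester F1. Diazo transfer (4-acetamidobenzenesulfonyl azide, Et3N, MeCN) would give the α-diazo β-keto ester F2. Rh2(OAc)4 in CH2Cl2 should then form C2–C3 by 1,5 insertion of the dirhodium carbenoid into the equatorial allylic C2–H bond with retention, giving 21 directly; the trans fusion then rests on the preference for the equatorial C–H, not on equilibration.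

Step 11. Bond formation between the two congested carbons C5 and C6 may be too slow, so that Lewis-acid cleavage of the acetonides or 1,2-addition takes over. The fallback sets out from 11 and returns at 18, using a small soft nucleophile and reagent control at C10. Base-catalysed Michael addition of benzyl acetoacetate (Cs2CO3 cat., MeCN, 0 °C) would give the acetoacetate adduct F3, trans at C6/C7. Noyori hydrogenation with RuCl2[(S)-binap] (H2, MeOH) should reduce only the β-keto ester carbonyl and set C10 as S, giving the hydroxy ester F4. Silylation (t-BuMe2SiOTf, 2,6-lutidine, −78 °C) would give the silyl ether F5, and hydrogenolysis (H2, Pd/C) the acid F6. Activation with carbonyldiimidazole and reaction with Mg(O2CCH2CO2Me)2 then gives 18.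

Step 20. Discrimination between the two hydroxyls may be poor (acylation at C9 or at both), and the enoyl chloride may isomerise from Z to E through a ketene. The fallback sets out from 25 and returns at 32, reversing the order of the esters and relying on stereoelectronic orthoester opening. Trimethyl (2R)-2-methylorthobutanoate (made from 31 through the nitrile by Pinner alcoholysis) with PPTS (cat.) would give the cyclic orthoester F7. Hydrolysis at pH 4 should open it to the axial ester, the C9 (R)-2-methylbutanoate F8, with the equatorial C8 hydroxyl free. Esterification of C8 with acid 28 (DCC, DMAP, 0 °C) then gives 32.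

Further compounds
F1 | step 12 | C1-methylene analogue of 18 (monocyclic methylene keto ester, C5 not defined) | C=C1C[C@H](C(C(=O)CC(=O)OC)[C@H](C)O[Si](C)(C)C(C)(C)C)[C@@H]([C@@]2(C)COC(C)(C)O2)[C@@H]3OC(C)(C)O[C@H]13
F2 | step 12 | α-diazo β-keto ester derived from F1 (diazo on C3) | C=C1C[C@H](C(C(=O)C(=[N+]=[N-])C(=O)OC)[C@H](C)O[Si](C)(C)C(C)(C)C)[C@@H]([C@@]2(C)COC(C)(C)O2)[C@@H]3OC(C)(C)O[C@H]13
F3 | step 11 | benzyl acetoacetate Michael adduct of 11 (C5 bears acetyl and CO2Bn; C5 not defined) | O=C1C[C@H](C(C(C)=O)C(=O)OCc2ccccc2)[C@@H]([C@@]2(C)COC(C)(C)O2)[C@@H]3OC(C)(C)O[C@H]13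
F4 | step 11 | β-hydroxy benzyl ester (C10 S, free hydroxyl; C5 not defined) | O=C1C[C@H](C([C@H](C)O)C(=O)OCc2ccccc2)[C@@H]([C@@]2(C)COC(C)(C)O2)[C@@H]3OC(C)(C)O[C@H]13
F5 | step 11 | tert-butyldimethylsilyl ether of F4 | O=C1C[C@H](C([C@H](C)O[Si](C)(C)C(C)(C)C)C(=O)OCc2ccccc2)[C@@H]([C@@]2(C)COC(C)(C)O2)[C@@H]3OC(C)(C)O[C@H]13
F6 | step 11 | carboxylic acid from F5 (C4 as CO2H) | O=C1C[C@H](C([C@H](C)O[Si](C)(C)C(C)(C)C)C(=O)O)[C@@H]([C@@]2(C)COC(C)(C)O2)[C@@H]3OC(C)(C)O[C@H]13
F7 | step 20 | cyclic methyl orthoester of 25 across O8/O9 carrying the (R)-butan-2-yl group (orthoester carbon not defined) | C=C1[C@H]2CC(=O)[C@@H]([C@H](C)O[Si](C)(C)C(C)(C)C)[C@@H]2[C@@H]([C@@]2(C)CO2)[C@@H]2OC(OC)([C@H](C)CC)O[C@H]12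
F8 | step 20 | C9 (R)-2-methylbutanoate of 25, free C8 hydroxyl | C=C1[C@H]2CC(=O)[C@@H]([C@H](C)O[Si](C)(C)C(C)(C)C)[C@@H]2[C@@H]([C@@]2(C)CO2)[C@H](O)[C@@H]1OC(=O)[C@H](C)CC
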